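**Retrosynthetic overview**
1. The quinone is unmasked last. The target comes from a tris-MOM hydroquinone isoflavan by acid deprotection and mild oxidation of ring B.
2. The pyran ring (ring C) and C3 come from an acyclic (E)-cinnamyl aryl ether in one flask: an enantioselective oxidative 1,2-shift of ring B from the benzylic carbon (future C4) to C3, Friedel-Crafts closure C4–C4a, then ionic reduction at C4.
3. The O1–C2 bond comes from Pd-catalysed allylic etherification of the ring A phenol with a ring B 1-arylallyl carbonate.
4. The ring A phenol comes from resorcinol (methylation, two rounds of metalation/hydroxylation). The ring B carbonate comes from catechol (methylation, double metalation/hydroxylation, MOM protection, lithiation/acrolein).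
5. Ring order: rings A and B enter as benzene rings. Ring C is the only ring built (step 10). Ring B becomes the quinone in step 11.

**Assumption:** the (R,R)-lactate-derived iodane is taken to attack the Si face of the alkene carbon next to the CH2O group; if the opposite sense is found, its (S,S)-antipode, made from the other lactate enantiomer, is used in the same way in step 10.

**Step 1**
Reactants: 1 resorcinol
Product: 2 1,3-dimethoxybenzene
Conditions: Me2SO4, K2CO3, acetone, reflux
Reagents that add atoms: dimethyl sulfate COS(=O)(=O)OC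
Why: Double Williamson O-methylation of the two phenoxides goes to completion under these conditions and no other nucleophilic site competes.

**Step 2**
Reactants: 2 1,3-dimethoxybenzene
Product: 5 2,6-dimethoxyphenol, via 2,6-dimethoxyphenyllithium 3 (not isolated), via dimethyl arylboronate 4 (not isolated)
Conditions: n-BuLi, THF, 0 °C to rt; B(OMe)3, −78 °C to rt; H2O2, AcOH, 0 °C
Reagents that add atoms: hydrogen peroxide OO
Why: Directed ortho-metalation occurs only at C2 between the two cooperating methoxy groups, and borylation followed by peroxide-induced boron-to-oxygen migration turns C–Li into C–OH.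

**Step 3**
Reactants: 5 2,6-dimethoxyphenol
Product: 6 1,3-dimethoxy-2-(methoxymethoxy)benzene
Conditions: MOMCl, K2CO3, DMF, rt
Reagents that add atoms: chloromethyl methyl ether COCCl
Why: O-alkylation of the phenoxide (MOM protection) masks the future 7-OH with a group that survives BuLi and leaves under mild acid at the end.

**Step 4**
Reactants: 6 1,3-dimethoxy-2-(methoxymethoxy)benzene
Product: 9 2,4-dimethoxy-3-(methoxymethoxy)phenol, via ring A aryllithium 7 (not isolated), via ring A dimethyl boronate 8 (not isolated)
Conditions: n-BuLi, TMEDA, THF, 0 °C; B(OMe)3, −78 °C to rt; H2O2, AcOH, 0 °C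
Reagents that add atoms: hydrogen peroxide OO
Why: Directed ortho-metalation next to a methoxy group gives one regioisomer because the two open ortho sites are equivalent by symmetry, and borylation-oxidation gives the phenol oxygen that becomes O1.

**Step 5**
Reactants: 10 catechol
Product: 11 1,2-dimethoxybenzene
Conditions: Me2SO4, K2CO3, acetone, reflux
Reagents that add atoms: dimethyl sulfate COS(=O)(=O)OC
Why: Double Williamson O-methylation installs the two methoxy groups that remain on the quinone.

**Step 6**
Reactants: 11 1,2-dimethoxybenzene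
Product: 14 2,3-dimethoxybenzene-1,4-diol, via 3,6-dilithioveratrole 12 (not isolated), via ring B bis(dimethyl boronate) 13 (not isolated)
Conditions: n-BuLi (3 equiv), TMEDA (3 equiv), Et2O–hexane, rt to reflux; B(OMe)3, −78 °C to rt; H2O2, AcOH, 0 °C, argon
Reagents that add atoms: hydrogen peroxide OO
Why: In this twofold directed ortho-metalation each methoxy group directs lithium to its own free ortho position (C3 and C6), and double borylation-oxidation installs both para-related hydroxyls in one operation.

**Step 7**
Reactants: 14 2,3-dimethoxybenzene-1,4-diol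
Product: 15 2,3-dimethoxy-1,4-bis(methoxymethoxy)benzene
Conditions: MOMCl, K2CO3, DMF, rt, argon
Reagents that add atoms: chloromethyl methyl ether COCCl
Why: Double MOM protection (phenoxide O-alkylation) locks the air-sensitive hydroquinone and provides strong directing groups for the next lithiation.

**Step 8**
Reactants: 15 2,3-dimethoxy-1,4-bis(methoxymethoxy)benzene; 16 acrolein
Product: 19 methyl 1-[3,4-dimethoxy-2,5-bis(methoxymethoxy)phenyl]prop-2-en-1-yl carbonate (racemic), via ring B aryllithium 17 (not isolated), via lithium allylic alkoxide 18 (not isolated)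
Conditions: n-BuLi, THF, 0 °C; acrolein, −78 °C; ClCO2Me, −78 to 0 °C
Reagents that add atoms: methyl chloroformate COC(=O)Cl
Why: OMOM-directed ortho-lithiation (both open sites equivalent), 1,2-addition to acrolein and in situ acylation of the alkoxide give the carbonate, whose racemic carbinol centre is erased in step 9.

**Step 9**
Reactants: 9 2,4-dimethoxy-3-(methoxymethoxy)phenol; 19 methyl 1-[3,4-dimethoxy-2,5-bis(methoxymethoxy)phenyl]prop-2-en-1-yl carbonate
Product: 20 1-{[(2E)-3-[3,4-dimethoxy-2,5-bis(methoxymethoxy)phenyl]prop-2-en-1-yl]oxy}-2,4-dimethoxy-3-(methoxymethoxy)benzene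
Conditions: Pd(PPh3)4 (3 mol %), THF, rt
Reagents that add atoms: none
Why: In this Tsuji-Trost allylic etherification zerovalent palladium ionises the carbonate with loss of CO2, the released methoxide deprotonates the phenol, and the phenoxide attacks the unhindered terminus of the syn 1-aryl-π-allyl complex to give the conjugated linear E ether.

**Step 10**
Reactants: 20 1-{[(2E)-3-[3,4-dimethoxy-2,5-bis(methoxymethoxy)phenyl]prop-2-en-1-yl]oxy}-2,4-dimethoxy-3-(methoxymethoxy)benzene
Product: 23 (3S)-3-[3,4-dimethoxy-2,5-bis(methoxymethoxy)phenyl]-6,8-dimethoxy-7-(methoxymethoxy)chromane, via acyclic S acetal 21 (not isolated), via 4-methoxyisoflavan 22 (not isolated)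
Conditions: (R,R)-ArLI(OAc)2 (ArL = 2,6-bis[(1R)-1-(methoxycarbonyl)ethoxy]phenyl, 1.2 equiv), BF3·OEt2, MeOH (3 equiv), CH2Cl2–CF3CH2OH 10:1, −78 to −40 °C; then Et3SiH (5 equiv), BF3·OEt2, −78 to −30 °C
Reagents that add atoms: none
Why: Proposed new method: the BF3-activated chiral aryl-λ3-iodane (trivalent iodine) adds to the Si face of C2 of the propenyl chain while MeOH caps the benzylic carbon, the very electron-rich ring B then displaces the aryl iodide nucleofuge from the rear through a phenonium ion (1,2-aryl shift with inversion, which makes the C3–C1' bond and sets 3S), the methoxycarbenium ion left at the old benzylic carbon (resting as acetal 21) is captured by ring A at its only free position ortho to O1 and para to OMOM (six-membered Friedel-Crafts closure of ring C), and the doubly oxygen-stabilised benzylic ether 22 is ionised and reduced by Et3SiH (ionic hydrogenation) faster than aryl MOM ethers are cleaved; the closest known reactions are the lactate-iodane-mediated enantioselective oxidative rearrangements of chalcones and 1,1-disubstituted alkenes, the aryl-iodide-catalysed migratory geminal difluorination of cinnamic acid derivatives and the Tl(NO3)3 chalcone-to-isoflavone aryl shift, none of which has been run on a cinnamyl aryl ether or ended by arene capture.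

**Step 11**
Reactants: 23 (3S)-3-[3,4-dimethoxy-2,5-bis(methoxymethoxy)phenyl]-6,8-dimethoxy-7-(methoxymethoxy)chromane
Product: 25 5-[(3S)-7-hydroxy-6,8-dimethoxychroman-3-yl]-2,3-dimethoxy-1,4-benzoquinone (CNP0121136.1), via hydroquinone 24 (not isolated)
Conditions: HCl (2 M), MeOH, 45 °C, argon; then FeCl3 (2.2 equiv), MeOH–H2O, 0 °C
Reagents that add atoms: none
Why: Acid-catalysed acetal exchange removes the three MOM groups, and FeCl3 oxidises the 2,3-dimethoxyhydroquinone of ring B, whose potential lies well below that of the hindered 2,6-dimethoxyphenol of ring A, to the quinone under non-basic conditions that leave C3 untouched.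

**Compound list**
1 | resorcinol | Oc1cccc(O)c1 | starting material
2 | 1,3-dimethoxybenzene | COc1cccc(OC)c1 | intermediate
3 | 2,6-dimethoxyphenyllithium | [Li]c1c(OC)cccc1OC | intermediate
4 | dimethyl (2,6-dimethoxyphenyl)boronate | COB(OC)c1c(OC)cccc1OC | intermediate
5 | 2,6-dimethoxyphenol | COc1cccc(OC)c1O | intermediate
6 | 1,3-dimethoxy-2-(methoxymethoxy)benzene | COCOc1c(OC)cccc1OC | intermediate
7 | [2,4-dimethoxy-3-(methoxymethoxy)phenyl]lithium | [Li]c1ccc(OC)c(OCOC)c1OC | intermediate
8 | dimethyl [2,4-dimethoxy-3-(methoxymethoxy)phenyl]boronate | COB(OC)c1ccc(OC)c(OCOC)c1OC | intermediate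
9 | 2,4-dimethoxy-3-(methoxymethoxy)phenol | COCOc1c(OC)ccc(O)c1OC | intermediate
10 | catechol | Oc1ccccc1O | starting material
11 | 1,2-dimethoxybenzene | COc1ccccc1OC | intermediate
12 | 3,6-dilithio-1,2-dimethoxybenzene | [Li]c1ccc([Li])c(OC)c1OC | intermediate
13 | tetramethyl (2,3-dimethoxy-1,4-phenylene)diboronate | COB(OC)c1ccc(B(OC)OC)c(OC)c1OC | intermediate
14 | 2,3-dimethoxybenzene-1,4-diol | COc1c(O)ccc(O)c1OC | intermediate
15 | 2,3-dimethoxy-1,4-bis(methoxymethoxy)benzene | COCOc1ccc(OCOC)c(OC)c1OC | intermediate
16 | acrolein | C=CC=O | starting material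
17 | [3,4-dimethoxy-2,5-bis(methoxymethoxy)phenyl]lithium | [Li]c1cc(OCOC)c(OC)c(OC)c1OCOC | intermediate
18 | lithium 1-[3,4-dimethoxy-2,5-bis(methoxymethoxy)phenyl]prop-2-en-1-olate (racemic) | [Li]OC(C=C)c1cc(OCOC)c(OC)c(OC)c1OCOC | intermediate
19 | methyl 1-[3,4-dimethoxy-2,5-bis(methoxymethoxy)phenyl]prop-2-en-1-yl carbonate (racemic) | C=CC(OC(=O)OC)c1cc(OCOC)c(OC)c(OC)c1OCOC | intermediate
20 | 1-{[(2E)-3-[3,4-dimethoxy-2,5-bis(methoxymethoxy)phenyl]prop-2-en-1-yl]oxy}-2,4-dimethoxy-3-(methoxymethoxy)benzene | COCOc1cc(/C=C/COc2ccc(OC)c(OCOC)c2OC)c(OCOC)c(OC)c1OC | intermediate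
21 | (2S)-2-[3,4-dimethoxy-2,5-bis(methoxymethoxy)phenyl]-3-[2,4-dimethoxy-3-(methoxymethoxy)phenoxy]propanal dimethyl acetal | COCOc1cc([C@H](C(OC)OC)COc2ccc(OC)c(OCOC)c2OC)c(OCOC)c(OC)c1OC | intermediate
22 | (3S)-3-[3,4-dimethoxy-2,5-bis(methoxymethoxy)phenyl]-4,6,8-trimethoxy-7-(methoxymethoxy)chromane (both C4 epimers) | COCOc1cc([C@H]2COc3c(OC)c(OCOC)c(OC)cc3C2OC)c(OCOC)c(OC)c1OC | intermediate
23 | (3S)-3-[3,4-dimethoxy-2,5-bis(methoxymethoxy)phenyl]-6,8-dimethoxy-7-(methoxymethoxy)chromane | COCOc1cc([C@H]2COc3c(OC)c(OCOC)c(OC)cc3C2)c(OCOC)c(OC)c1OC | intermediate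
24 | 2-[(3S)-7-hydroxy-6,8-dimethoxychroman-3-yl]-5,6-dimethoxybenzene-1,4-diol | COc1c(O)cc([C@H]2COc3c(OC)c(O)c(OC)cc3C2)c(O)c1OC | intermediate
25 | 5-[(3S)-7-hydroxy-6,8-dimethoxychroman-3-yl]-2,3-dimethoxy-1,4-benzoquinone | COC1=C(OC)C(=O)C([C@H]2COc3c(cc(OC)c(O)c3OC)C2)=CC1=O | target

**Step count**
- Total: 11 steps.
- Longest linear sequence: 7 steps (1, 2, 3, 4, 9, 10, 11 or 5, 6, 7, 8, 9, 10, 11).

**Three steps most likely to fail**

1. **Step 10 (the new step).**
   - Risks: electron-transfer oxidation of the two tetra-alkoxyarenes by the activated iodane; early loss of the 2'-O-MOM group; proton loss from C3 of the C4 cation, which gives the isoflavene and erodes the ee; and an unknown level and sense of induction.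
   - Fallback with known chemistry, from 20 back to 23. PhI(OH)OTs in MeOH at rt brings about the same aryl shift without stereocontrol and gives the racemic dimethyl acetal F1. BF3·OEt2 in CH2Cl2 at −40 °C closes it to the racemic 4-methoxyisoflavan F2. On warming to 0 °C this loses methanol to give the isoflav-3-ene F3. Asymmetric hydrogenation of this trisubstituted alkene then sets 3S and gives 23. The catalyst is a cationic iridium phosphinite-oxazoline complex, [Ir(cod)(L)]B[3,5-(CF3)2C6H3]4 (1 mol %, ligand antipode chosen for the S product), under H2 at 50 bar in CH2Cl2 at rt.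

2. **Step 6.**
   - Risks: the second lithiation may stay incomplete, and the hydroquinone is sensitive to over-oxidation during the peroxide stage.
   - Fallback from 11 back to 14. A single lithiation (n-BuLi, TMEDA, Et2O, rt) gives 2,3-dimethoxyphenyllithium F4. B(OMe)3 gives dimethyl (2,3-dimethoxyphenyl)boronate F5, and H2O2/AcOH gives 2,3-dimethoxyphenol F6. Teuber oxidation with (KSO3)2NO in aqueous KH2PO4/acetone places the second oxygen para to the first and gives 2,3-dimethoxy-1,4-benzoquinone F7. Na2S2O4 in Et2O/H2O reduces it to 14.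

3. **Step 9.**
   - Risks: the very electron-rich carbonate 19 may decompose before use, and the ether can re-ionise on palladium and drift to C-allylated phenol.
   - Fallback from 18 back to 20. The alkoxide of step 8 is quenched with aqueous NH4Cl instead of ClCO2Me to give the racemic 1-arylprop-2-en-1-ol F8. Ph3SiOReO3 (2 mol %, Et2O, 0 °C) effects the 1,3-transposition, driven by conjugation, to the (E)-cinnamyl alcohol F9. Mitsunobu etherification with 9 (PPh3, DIAD, THF, 0 °C) gives 20 by direct SN2 displacement without any π-allyl intermediate.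

**Further compounds**
F1 | step 10 | racemic 2-[3,4-dimethoxy-2,5-bis(methoxymethoxy)phenyl]-3-[2,4-dimethoxy-3-(methoxymethoxy)phenoxy]propanal dimethyl acetal | COCOc1cc(C(C(OC)OC)COc2ccc(OC)c(OCOC)c2OC)c(OCOC)c(OC)c1OC
F2 | step 10 | racemic 3-[3,4-dimethoxy-2,5-bis(methoxymethoxy)phenyl]-4,6,8-trimethoxy-7-(methoxymethoxy)chromane | COCOc1cc(C2COc3c(OC)c(OCOC)c(OC)cc3C2OC)c(OCOC)c(OC)c1OC
F3 | step 10 | 3-[3,4-dimethoxy-2,5-bis(methoxymethoxy)phenyl]-6,8-dimethoxy-7-(methoxymethoxy)-2H-chromene | COCOc1cc(C2=Cc3cc(OC)c(OCOC)c(OC)c3OC2)c(OCOC)c(OC)c1OC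
F4 | step 6 | 2,3-dimethoxyphenyllithium | [Li]c1cccc(OC)c1OC
F5 | step 6 | dimethyl (2,3-dimethoxyphenyl)boronate | COB(OC)c1cccc(OC)c1OC
F6 | step 6 | 2,3-dimethoxyphenol | COc1cccc(O)c1OC
F7 | step 6 | 2,3-dimethoxy-1,4-benzoquinone | COC1=C(OC)C(=O)C=CC1=O
F8 | step 9 | racemic 1-[3,4-dimethoxy-2,5-bis(methoxymethoxy)phenyl]prop-2-en-1-ol | C=CC(O)c1cc(OCOC)c(OC)c(OC)c1OCOC
F9 | step 9 | (2E)-3-[3,4-dimethoxy-2,5-bis(methoxymethoxy)phenyl]prop-2-en-1-ol | OC/C=C/c1cc(OCOC)c(OC)c(OC)c1OCOC
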